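The route rests on the C7–C8 bond, which ties the β-carbon of the α-methylene-γ-lactone to carbinol C8 inside the nine-membered oxa-ring C8–C9–C10–O–C3–C4=C5–C6–C7. In seco-aldehyde 24 the 3(2H)-furanone and a 3-(bromomethyl)butenolide are already closed. A CrCl2-mediated intramolecular carbonyl allylation then closes this last ring (and with it the ten-membered carbocycle), sets C7 and C8, and unveils the exocyclic C11=C13 methylene in one operation. The step exploits the homoallylic-alcohol pattern C8(OH)–C7–C11=C13. Stannane 7, acid 10 and iodo dienol 16 are joined by esterification, ring-closing metathesis and carbonylative Stille coupling; a Mitsunobu esterification finally inverts C8.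

Key step: step 17

Remarks.
- Atom numbers are germacrane numbers of the target: C1 ketone; C2, C3 furanone CH= and O–C=; C4=C5 olefin; C6 lactone O–CH; C7 ring-fusion CH; C8 acyloxy CH; C9 CH2; C10 quaternary C(CH3)O; C11=C13 exocyclic methylene; C12 lactone C=O; C14 CH3; C15 CH2OH.
- PMB = 4-methoxybenzyl, TBS = tert-butyldimethylsilyl, TBDPS = tert-butyldiphenylsilyl.
- Assumption: the allylation follows the chair model and gives the 7,8-anti (8S) alcohol, so the ester is introduced with inversion. If the 8R alcohol forms instead, it is acylated directly (see fallback for step 17).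
- Compounds 1, 8, 11 and 12 are taken as commercially available.

Step 1
Reactants: 1 4-[(4-methoxybenzyl)oxy]but-1-yne
Product: 3 (2E)-5-[(4-methoxybenzyl)oxy]-3-methylpent-2-en-1-ol, via alkenyl(dimethyl)alane 2 (not isolated)
Conditions: AlMe3 (2.5 equiv), Cp2ZrCl2 (25 mol%), CH2Cl2, 0 °C to rt; then (CH2O)n, THF, 0 °C to rt; aq. Rochelle salt
Reagents that add atoms: trimethylaluminium (C[Al](C)C); formaldehyde from paraformaldehyde (C=O)
Why: Negishi zirconium-catalysed carboalumination adds CH3–Al syn across the terminal alkyne with Al at the terminus, and hydroxymethylation of the alkenylalane with retention should give only the E-trisubstituted allylic alcohol.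

Step 2
Reactants: 3 (2E)-5-[(4-methoxybenzyl)oxy]-3-methylpent-2-en-1-ol
Product: 4 [(2S,3S)-3-{2-[(4-methoxybenzyl)oxy]ethyl}-3-methyloxiran-2-yl]methanol
Conditions: Ti(OiPr)4 (10 mol%), L-(+)-diethyl tartrate (12 mol%), t-BuOOH, 4 Å MS, CH2Cl2, −20 °C
Reagents that add atoms: tert-butyl hydroperoxide (CC(C)(C)OO)
Why: Sharpless asymmetric epoxidation; with L-(+)-tartrate the oxygen is delivered to the face that gives the 2S,3S epoxide (as with geraniol), which fixes the future C10 stereocentre.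

Step 3
Reactants: 4 [(2S,3S)-3-{2-[(4-methoxybenzyl)oxy]ethyl}-3-methyloxiran-2-yl]methanol
Product: 5 (2R,3S)-2-(chloromethyl)-3-{2-[(4-methoxybenzyl)oxy]ethyl}-3-methyloxirane
Conditions: PPh3, CCl4, NaHCO3, reflux
Reagents that add atoms: tetrachloromethane (ClC(Cl)(Cl)Cl)
Why: Buffered Appel chlorination (SN2 at the primary carbon) leaves the epoxide and both stereocentres untouched; the descriptor at C2 changes only because Cl raises the CIP priority.

Step 4
Reactants: 5 (2R,3S)-2-(chloromethyl)-3-{2-[(4-methoxybenzyl)oxy]ethyl}-3-methyloxirane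
Product: 7 (3S)-5-[(4-methoxybenzyl)oxy]-3-methyl-1-(tributylstannyl)pent-1-yn-3-ol, via dilithio alkynolate 6 (not isolated)
Conditions: n-BuLi (3.1 equiv), THF, −78 °C; then Bu3SnCl (1.05 equiv), −78 to 0 °C; aq. NaHCO3
Reagents that add atoms: tributyltin chloride (CCCC[Sn](Cl)(CCCC)CCCC)
Why: Base-induced fragmentation of the 2,3-epoxy chloride (α-lithiation, β-opening of the epoxide to a chlorovinyl alkoxide, loss of HCl) gives the propargylic alkoxide without breaking the C–O bond of the tertiary carbinol, so C10 stays S; the lithium acetylide is then C-stannylated.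

Step 5
Reactants: 8 ethyl 2-(hydroxymethyl)prop-2-enoate
Product: 9 ethyl 2-({[tert-butyl(dimethyl)silyl]oxy}methyl)prop-2-enoate
Conditions: TBSCl, imidazole, CH2Cl2, 0 °C to rt
Reagents that add atoms: tert-butyldimethylsilyl chloride (CC(C)(C)[Si](C)(C)Cl)
Why: Standard silylation of a primary allylic alcohol.

Step 6
Reactants: 9 ethyl 2-({[tert-butyl(dimethyl)silyl]oxy}methyl)prop-2-enoate
Product: 10 2-({[tert-butyl(dimethyl)silyl]oxy}methyl)prop-2-enoic acid
Conditions: LiOH·H2O, THF/H2O, 0 °C; then 1 M HCl to pH 4 at 0 °C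
Reagents that add atoms: lithium hydroxide ([Li+].[OH-])
Why: Saponification of the ethyl ester by acyl–oxygen cleavage; the primary TBS ether should survive LiOH and brief acidification to pH 4.

Step 7
Reactants: 11 tert-butyl(diphenyl)(prop-2-yn-1-yloxy)silane; 12 (2E)-but-2-enal
Product: 14 (4S,5E)-1-{[tert-butyl(diphenyl)silyl]oxy}hept-5-en-2-yn-4-ol, via alkynyl(methyl)zinc 13 (not isolated)
Conditions: 11 (3 equiv), ZnMe2 (3 equiv), (R,R)-ProPhenol (10 mol%; the antipodal ligand is used should the induction run the other way), Ph3P=O (20 mol%), toluene, 0 °C; then 12, 4 °C; aq. NH4Cl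
Reagents that add atoms: none
Why: Zinc–ProPhenol-catalysed enantioselective alkynylation of an enal: the dinuclear zinc complex binds aldehyde and alkynyl group and transfers the alkynyl group to the Re face in a 1,2-sense, giving the 4S carbinol that becomes C6.

Step 8
Reactants: 14 (4S,5E)-1-{[tert-butyl(diphenyl)silyl]oxy}hept-5-en-2-yn-4-ol
Product: 16 (2Z,4S,5E)-1-{[tert-butyl(diphenyl)silyl]oxy}-2-iodohepta-2,5-dien-4-ol, via sodium vinylalanate 15 (not isolated)
Conditions: NaAlH2(OCH2CH2OCH3)2 (1.6 equiv), THF, 0 °C; EtOAc; then I2, THF, −78 °C; aq. Na2S2O3/Rochelle salt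
Reagents that add atoms: iodine (II)
Why: Hydroxyl-directed trans-hydroalumination of the propargylic alcohol puts aluminium on the distal alkyne carbon in a five-membered oxa-aluminacycle, and iodinolysis with retention gives the Z vinyl iodide (iodine cis to the carbinol carbon), the geometry needed for C4=C5.

Step 9
Reactants: 16 (2Z,4S,5E)-1-{[tert-butyl(diphenyl)silyl]oxy}-2-iodohepta-2,5-dien-4-ol; 10 2-({[tert-butyl(dimethyl)silyl]oxy}methyl)prop-2-enoic acid
Product: 17 (2Z,4S,5E)-1-{[tert-butyl(diphenyl)silyl]oxy}-2-iodohepta-2,5-dien-4-yl 2-({[tert-butyl(dimethyl)silyl]oxy}methyl)prop-2-enoate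
Conditions: EDC·HCl, DMAP (10 mol%), CH2Cl2, 0 °C to rt
Reagents that add atoms: none
Why: Steglich esterification of the secondary alcohol touches no stereocentre and keeps the C6 oxygen acylated from here on, so the Z-γ-hydroxy olefin never meets an electrophilic C3.

Step 10
Reactants: 17 (2Z,4S,5E)-1-{[tert-butyl(diphenyl)silyl]oxy}-2-iodohepta-2,5-dien-4-yl 2-({[tert-butyl(dimethyl)silyl]oxy}methyl)prop-2-enoate
Product: 18 (5S)-3-({[tert-butyl(dimethyl)silyl]oxy}methyl)-5-[(1Z)-3-{[tert-butyl(diphenyl)silyl]oxy}-2-iodoprop-1-en-1-yl]furan-2(5H)-one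
Conditions: second-generation Grubbs catalyst [RuCl2(=CHPh)(PCy3)(H2IMes)] (5 mol%), CH2Cl2 (5 mM), 40 °C
Reagents that add atoms: none
Why: Ring-closing metathesis between the propenyl group and the 1,1-disubstituted acrylate expels propene and forms the trisubstituted butenolide (C7=C11, with C13 as CH2OTBS); the iodo-substituted trisubstituted olefin should be inert to the ruthenium carbene.

Step 11
Reactants: 18 (5S)-3-({[tert-butyl(dimethyl)silyl]oxy}methyl)-5-[(1Z)-3-{[tert-butyl(diphenyl)silyl]oxy}-2-iodoprop-1-en-1-yl]furan-2(5H)-one; 7 (3S)-5-[(4-methoxybenzyl)oxy]-3-methyl-1-(tributylstannyl)pent-1-yn-3-ol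
Product: 19 (5R)-3-({[tert-butyl(dimethyl)silyl]oxy}methyl)-5-[(1Z,6S)-2-({[tert-butyl(diphenyl)silyl]oxy}methyl)-6-hydroxy-8-[(4-methoxybenzyl)oxy]-6-methyl-3-oxooct-1-en-4-yn-1-yl]furan-2(5H)-one
Conditions: PdCl2(PPh3)2 (5 mol%), CO (3 atm), THF, 45 °C
Reagents that add atoms: carbon monoxide ([C-]#[O+])
Why: Stille carbonylative cross-coupling (oxidative addition of the vinyl iodide, CO insertion, transmetalation from the alkynylstannane) should give the cross-conjugated γ-hydroxy ynone with retention of the Z geometry under base-free conditions that spare the epimerisable butenolide C6–H.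

Step 12
Reactants: 19 the γ-hydroxy ynone of step 11
Product: 20 (5R)-3-({[tert-butyl(dimethyl)silyl]oxy}methyl)-5-[(1Z)-3-{[tert-butyl(diphenyl)silyl]oxy}-2-[(5S)-5-{2-[(4-methoxybenzyl)oxy]ethyl}-5-methyl-4-oxo-4,5-dihydrofuran-2-yl]prop-1-en-1-yl]furan-2(5H)-one
Conditions: (4-CF3C6H4)3PAuCl (5 mol%), AgOTf (5 mol%), H2O (1 equiv), toluene, rt
Reagents that add atoms: water (O)
Why: Gold-catalysed hydration of the ynone at C1 followed by cyclodehydration of the tertiary hydroxyl onto the C3 ketone (the known cyclisation of γ-hydroxy alkynones, water being regenerated) should give the 3(2H)-furanone; C10 is not involved.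

Step 13
Reactants: 20 the furanone–butenolide of step 12
Product: 21 (5R)-3-(hydroxymethyl)-5-[(1Z)-3-{[tert-butyl(diphenyl)silyl]oxy}-2-[(5S)-5-{2-[(4-methoxybenzyl)oxy]ethyl}-5-methyl-4-oxo-4,5-dihydrofuran-2-yl]prop-1-en-1-yl]furan-2(5H)-one
Conditions: HF·pyridine, pyridine, THF, 0 °C
Reagents that add atoms: none
Why: Buffered HF·pyridine cleaves a primary TBS ether much faster than a primary TBDPS ether, and the PMB ether is inert.

Step 14
Reactants: 21 the C13 alcohol of step 13
Product: 22 (5R)-3-(bromomethyl)-5-[(1Z)-3-{[tert-butyl(diphenyl)silyl]oxy}-2-[(5S)-5-{2-[(4-methoxybenzyl)oxy]ethyl}-5-methyl-4-oxo-4,5-dihydrofuran-2-yl]prop-1-en-1-yl]furan-2(5H)-one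
Conditions: CBr4, PPh3, CH2Cl2, 0 °C
Reagents that add atoms: tetrabromomethane (BrC(Br)(Br)Br)
Why: Appel bromination of the primary allylic alcohol under neutral conditions gives the conjugated primary bromide.

Step 15
Reactants: 22 the bromide of step 14
Product: 23 (5R)-3-(bromomethyl)-5-[(1Z)-3-{[tert-butyl(diphenyl)silyl]oxy}-2-[(5S)-5-(2-hydroxyethyl)-5-methyl-4-oxo-4,5-dihydrofuran-2-yl]prop-1-en-1-yl]furan-2(5H)-one
Conditions: DDQ, CH2Cl2/pH 7 buffer, 0 °C to rt
Reagents that add atoms: none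
Why: Oxidative cleavage of the PMB ether by DDQ is neutral and should leave the allylic bromide, the silyl ether and the electron-poor olefins untouched.

Step 16
Reactants: 23 the C8 alcohol of step 15
Product: 24 (5R)-3-(bromomethyl)-5-[(1Z)-3-{[tert-butyl(diphenyl)silyl]oxy}-2-[(5S)-5-methyl-4-oxo-5-(2-oxoethyl)-4,5-dihydrofuran-2-yl]prop-1-en-1-yl]furan-2(5H)-one
Conditions: Dess–Martin periodinane, NaHCO3, CH2Cl2, 0 °C to rt; used at once
Reagents that add atoms: none
Why: Buffered Dess–Martin oxidation gives the aldehyde without amine base, which avoids β-elimination of the furanone oxygen from the β-alkoxy aldehyde and epimerisation at C6.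

Step 17
Reactants: 24 the seco-aldehyde of step 16
Product: 26 macrocyclic (6R,7R,8S,10S)-8-alcohol (15-O-TBDPS-8-epi-8-O-desmethacryloyl target), via allylchromium dichloride 25 (not isolated)
Conditions: CrCl2 (8 equiv), THF, rt, 24 added by syringe pump over 10 h (final 2 mM); aq. NH4Cl
Reagents that add atoms: none
Why: Two equivalents of CrCl2 reduce the allylic C13–Br bond to an allylchromium dichloride of trivalent chromium, which binds the aldehyde and attacks it through its γ-carbon C7 (SE2′) in a six-membered chair Zimmerman–Traxler transition state, forming C7–C8 and shifting the double bond to C11=C13. The closest known reaction type is the Nozaki–Hiyama (chromium Barbier) allylation of aldehydes by 2-(bromomethyl)acrylates and 3-(bromomethyl)butenolides, including its high-dilution use for macrocyclic α-methylene lactones. The closure is a 9-exo-trig attack on the aldehyde for the oxa-ring C8–C9–C10–O–C3–C4=C5–C6–C7 and at the same time 10-exo-trig for the carbocycle C1–C10. C7 is controlled by the existing C6 stereocentre: C8 adds to the butenolide face anti to the C5 substituent, giving the trans-fused lactone (7R), which is also the less strained way for the seven-atom tether to reach C7 (C5–C6–C7–C8 torsion near 130°). C8 is controlled by the chair: the lactone ring holds C6 trans to C13 (an E-type γ-substituent) and C9 lies pseudo-equatorial on the outer edge of the butenolide, so the 7,8-anti alcohol (8S) is expected. The step needs γ- over α-attack (the cyclic transition state delivers γ; α-attack would require an eleven-membered ring), cyclisation over oligomerisation (slow addition, 2 mM) and reduction of the allylic bromide in the presence of aldehyde, furanone and lactone, which CrCl2 should provide.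

Step 18
Reactants: 26 macrocyclic (6R,7R,8S,10S)-8-alcohol
Product: 27 15-O-TBDPS ether of the target, (6R,7R,8R,10S)-8-methacrylate
Conditions: methacrylic acid, PPh3, DIAD (betaine pre-formed), toluene, 0 °C to rt, BHT (trace)
Reagents that add atoms: methacrylic acid (C=C(C)C(=O)O)
Why: Mitsunobu esterification: the C8 alkoxyphosphonium is displaced by methacrylate with SN2 inversion, converting 8S into the required 8R ester, and pre-forming the betaine keeps free phosphine away from the α-methylene lactone.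

Step 19
Reactants: 27 15-O-TBDPS ether of the target
Product: 28 target, (6R,7R,8R,10S,4Z)-15-hydroxy furanoheliangolide 8-methacrylate
Conditions: HF·pyridine, pyridine, THF, 0 °C to rt
Reagents that add atoms: none
Why: Buffered fluoride cleavage of the primary allylic TBDPS ether is non-basic and should be tolerated by both Michael acceptors and the methacrylate.

Compound list
1 | 4-[(4-methoxybenzyl)oxy]but-1-yne | C#CCCOCc1ccc(OC)cc1 | starting material
2 | dimethyl{(1E)-4-[(4-methoxybenzyl)oxy]-2-methylbut-1-en-1-yl}alane | C[Al](C)/C=C(\C)CCOCc1ccc(OC)cc1 | intermediate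
3 | (2E)-5-[(4-methoxybenzyl)oxy]-3-methylpent-2-en-1-ol | OC/C=C(\C)CCOCc1ccc(OC)cc1 | intermediate
4 | [(2S,3S)-3-{2-[(4-methoxybenzyl)oxy]ethyl}-3-methyloxiran-2-yl]methanol | OC[C@@H]1O[C@@]1(C)CCOCc1ccc(OC)cc1 | intermediate
5 | (2R,3S)-2-(chloromethyl)-3-{2-[(4-methoxybenzyl)oxy]ethyl}-3-methyloxirane | ClC[C@@H]1O[C@@]1(C)CCOCc1ccc(OC)cc1 | intermediate
6 | dilithium salt (acetylide and alkoxide) of (3S)-5-[(4-methoxybenzyl)oxy]-3-methylpent-1-yn-3-ol | [Li]C#C[C@@](C)(O[Li])CCOCc1ccc(OC)cc1 | intermediate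
7 | (3S)-5-[(4-methoxybenzyl)oxy]-3-methyl-1-(tributylstannyl)pent-1-yn-3-ol | CCCC[Sn](CCCC)(CCCC)C#C[C@@](C)(O)CCOCc1ccc(OC)cc1 | intermediate
8 | ethyl 2-(hydroxymethyl)prop-2-enoate | C=C(CO)C(=O)OCC | starting material
9 | ethyl 2-({[tert-butyl(dimethyl)silyl]oxy}methyl)prop-2-enoate | C=C(CO[Si](C)(C)C(C)(C)C)C(=O)OCC | intermediate
10 | 2-({[tert-butyl(dimethyl)silyl]oxy}methyl)prop-2-enoic acid | C=C(CO[Si](C)(C)C(C)(C)C)C(=O)O | intermediate
11 | tert-butyl(diphenyl)(prop-2-yn-1-yloxy)silane | C#CCO[Si](c1ccccc1)(c1ccccc1)C(C)(C)C | starting material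
12 | (2E)-but-2-enal | C/C=C/C=O | starting material
13 | (3-{[tert-butyl(diphenyl)silyl]oxy}prop-1-yn-1-yl)(methyl)zinc | C[Zn]C#CCO[Si](c1ccccc1)(c1ccccc1)C(C)(C)C | intermediate
14 | (4S,5E)-1-{[tert-butyl(diphenyl)silyl]oxy}hept-5-en-2-yn-4-ol | C/C=C/[C@H](O)C#CCO[Si](c1ccccc1)(c1ccccc1)C(C)(C)C | intermediate
15 | sodium 2,5-dihydro-1,2-oxaluminolate (vinylalanate; Al on C4, O on C6, two 2-methoxyethoxy ligands) | C/C=C/[C@@H]1O[Al-](OCCOC)(OCCOC)C(CO[Si](c2ccccc2)(c2ccccc2)C(C)(C)C)=C1.[Na+] | intermediate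
16 | (2Z,4S,5E)-1-{[tert-butyl(diphenyl)silyl]oxy}-2-iodohepta-2,5-dien-4-ol | C/C=C/[C@H](O)/C=C(\I)CO[Si](c1ccccc1)(c1ccccc1)C(C)(C)C | intermediate
17 | (2Z,4S,5E)-1-{[tert-butyl(diphenyl)silyl]oxy}-2-iodohepta-2,5-dien-4-yl 2-({[tert-butyl(dimethyl)silyl]oxy}methyl)prop-2-enoate | C/C=C/[C@H](OC(=O)C(=C)CO[Si](C)(C)C(C)(C)C)/C=C(\I)CO[Si](c1ccccc1)(c1ccccc1)C(C)(C)C | intermediate
18 | (5S)-3-({[tert-butyl(dimethyl)silyl]oxy}methyl)-5-[(1Z)-3-{[tert-butyl(diphenyl)silyl]oxy}-2-iodoprop-1-en-1-yl]furan-2(5H)-one | I/C(CO[Si](c1ccccc1)(c1ccccc1)C(C)(C)C)=C\[C@H]1OC(=O)C(CO[Si](C)(C)C(C)(C)C)=C1 | intermediate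
19 | (5R)-3-({[tert-butyl(dimethyl)silyl]oxy}methyl)-5-[(1Z,6S)-2-({[tert-butyl(diphenyl)silyl]oxy}methyl)-6-hydroxy-8-[(4-methoxybenzyl)oxy]-6-methyl-3-oxooct-1-en-4-yn-1-yl]furan-2(5H)-one | O=C(C#C[C@@](C)(O)CCOCc1ccc(OC)cc1)/C(CO[Si](c1ccccc1)(c1ccccc1)C(C)(C)C)=C\[C@H]1OC(=O)C(CO[Si](C)(C)C(C)(C)C)=C1 | intermediate
20 | (5R)-3-({[tert-butyl(dimethyl)silyl]oxy}methyl)-5-[(1Z)-3-{[tert-butyl(diphenyl)silyl]oxy}-2-[(5S)-5-{2-[(4-methoxybenzyl)oxy]ethyl}-5-methyl-4-oxo-4,5-dihydrofuran-2-yl]prop-1-en-1-yl]furan-2(5H)-one | COc1ccc(cc1)COCC[C@]1(C)OC(=CC1=O)/C(CO[Si](c1ccccc1)(c1ccccc1)C(C)(C)C)=C\[C@H]1OC(=O)C(CO[Si](C)(C)C(C)(C)C)=C1 | intermediate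
21 | (5R)-3-(hydroxymethyl) analogue of 20 | COc1ccc(cc1)COCC[C@]1(C)OC(=CC1=O)/C(CO[Si](c1ccccc1)(c1ccccc1)C(C)(C)C)=C\[C@H]1OC(=O)C(CO)=C1 | intermediate
22 | (5R)-3-(bromomethyl) analogue of 20 | COc1ccc(cc1)COCC[C@]1(C)OC(=CC1=O)/C(CO[Si](c1ccccc1)(c1ccccc1)C(C)(C)C)=C\[C@H]1OC(=O)C(CBr)=C1 | intermediate
23 | (5R)-3-(bromomethyl)-5-[(1Z)-3-{[tert-butyl(diphenyl)silyl]oxy}-2-[(5S)-5-(2-hydroxyethyl)-5-methyl-4-oxo-4,5-dihydrofuran-2-yl]prop-1-en-1-yl]furan-2(5H)-one | OCC[C@]1(C)OC(=CC1=O)/C(CO[Si](c1ccccc1)(c1ccccc1)C(C)(C)C)=C\[C@H]1OC(=O)C(CBr)=C1 | intermediate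
24 | (5R)-3-(bromomethyl)-5-[(1Z)-3-{[tert-butyl(diphenyl)silyl]oxy}-2-[(5S)-5-methyl-4-oxo-5-(2-oxoethyl)-4,5-dihydrofuran-2-yl]prop-1-en-1-yl]furan-2(5H)-one (seco-aldehyde) | O=CC[C@]1(C)OC(=CC1=O)/C(CO[Si](c1ccccc1)(c1ccccc1)C(C)(C)C)=C\[C@H]1OC(=O)C(CBr)=C1 | intermediate
25 | allylchromium dichloride from 24 (Cr on C13) | O=CC[C@]1(C)OC(=CC1=O)/C(CO[Si](c1ccccc1)(c1ccccc1)C(C)(C)C)=C\[C@H]1OC(=O)C(C[Cr](Cl)Cl)=C1 | intermediate
26 | macrocyclic (6R,7R,8S,10S)-8-alcohol, 15-O-TBDPS-8-epi-8-O-desmethacryloyl target | O[C@H]1C[C@]2(C)OC(=CC2=O)/C(CO[Si](c2ccccc2)(c2ccccc2)C(C)(C)C)=C\[C@H]2OC(=O)C(=C)[C@@H]21 | intermediate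
27 | 15-O-TBDPS ether of the target, (6R,7R,8R,10S)-8-methacrylate | C=C(C)C(=O)O[C@@H]1C[C@]2(C)OC(=CC2=O)/C(CO[Si](c2ccccc2)(c2ccccc2)C(C)(C)C)=C\[C@H]2OC(=O)C(=C)[C@@H]21 | intermediate
28 | target, (6R,7R,8R,10S,4Z)-15-hydroxy-1-oxo-3,10-epoxygermacra-2,4,11(13)-trien-12,6-olide 8-methacrylate | C=C(C)C(=O)O[C@@H]1C[C@]2(C)OC(=CC2=O)/C(CO)=C\[C@H]2OC(=O)C(=C)[C@@H]21 | target

Total step count: 19. Longest linear sequence: 13 steps (steps 7–19 from 11 and 12; equally steps 1–4 then 11–19, or steps 5–6 then 9–19).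

Steps most likely to fail

Step 17 (key step). Intermolecular allylation may outrun the strained nine-membered closure and give oligomers. The allylchromium may be protonated, the β-alkoxy aldehyde may lose the furanone oxygen by β-elimination, or the aldehyde may react through a non-chair arrangement and give the other C8 epimer. The fallback replaces the reductive closed-transition-state allylation by a Lewis-acid-promoted allylstannane addition through an open transition state. It sets out from 23: Zn dust and Bu3SnCl in THF/aq. NH4Cl should convert the allylic bromide into the allylstannane alcohol F1. Dess–Martin oxidation gives the allylstannane aldehyde F2. BF3·OEt2 in CH2Cl2 at −78 °C under high dilution should close the same C7–C8 bond. An antiperiplanar open transition state is expected to favour the 7,8-syn alcohol, the (8R)-macrocyclic alcohol F3, which is acylated directly with methacrylic anhydride and DMAP to come back at 27. Any 8S alcohol formed is 26 and continues through step 18. The same direct acylation is used if step 17 itself delivers the (8R)-macrocyclic alcohol F3.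

Step 18. The activated C8 oxygen may be lost by elimination toward C9 or C7 instead of substitution. Free phosphine may add to the exocyclic methylene, or participation of the lactone may lead to retention or translactonisation. The fallback separates activation from displacement. It sets out from 26: ClCH2SO2Cl and pyridine in CH2Cl2 at 0 °C give the C8 chloromethanesulfonate F4, which is displaced with inversion by caesium methacrylate and 18-crown-6 in toluene at 60 °C, coming back at 27.

Step 11. Transmetalation may precede CO insertion and give the non-carbonylative enyne. Zerovalent palladium may ionise the allylic C6–O lactone bond, or the alkynylstannane may be protodestannylated. The fallback forms the C3–C4 bond by a Nozaki–Hiyama–Kishi addition instead of palladium catalysis. It sets out from 5: the same n-BuLi fragmentation is used, but the dilithio species 6 is quenched with DMF to give the ynal (4S)-4-hydroxy-6-[(4-methoxybenzyl)oxy]-4-methylhex-2-ynal F5. Vinyl iodide 18 and F5 are coupled with CrCl2 and catalytic NiCl2 in DMF to the C3 carbinol F6 (both C3 epimers), and MnO2 oxidation comes back at 19.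

Further compounds
F1 | step 17 | (5R)-5-[(1Z)-3-{[tert-butyl(diphenyl)silyl]oxy}-2-[(5S)-5-(2-hydroxyethyl)-5-methyl-4-oxo-4,5-dihydrofuran-2-yl]prop-1-en-1-yl]-3-[(tributylstannyl)methyl]furan-2(5H)-one | OCC[C@]1(C)OC(=CC1=O)/C(CO[Si](c1ccccc1)(c1ccccc1)C(C)(C)C)=C\[C@H]1OC(=O)C(C[Sn](CCCC)(CCCC)CCCC)=C1
F2 | step 17 | (5R)-5-[(1Z)-3-{[tert-butyl(diphenyl)silyl]oxy}-2-[(5S)-5-methyl-4-oxo-5-(2-oxoethyl)-4,5-dihydrofuran-2-yl]prop-1-en-1-yl]-3-[(tributylstannyl)methyl]furan-2(5H)-one | O=CC[C@]1(C)OC(=CC1=O)/C(CO[Si](c1ccccc1)(c1ccccc1)C(C)(C)C)=C\[C@H]1OC(=O)C(C[Sn](CCCC)(CCCC)CCCC)=C1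
F3 | step 17 | macrocyclic (6R,7R,8R,10S)-8-alcohol, 15-O-TBDPS-8-O-desmethacryloyl target | O[C@@H]1C[C@]2(C)OC(=CC2=O)/C(CO[Si](c2ccccc2)(c2ccccc2)C(C)(C)C)=C\[C@H]2OC(=O)C(=C)[C@@H]21
F4 | step 18 | (8S)-chloromethanesulfonate of 26 | ClCS(=O)(=O)O[C@H]1C[C@]2(C)OC(=CC2=O)/C(CO[Si](c2ccccc2)(c2ccccc2)C(C)(C)C)=C\[C@H]2OC(=O)C(=C)[C@@H]21
F5 | step 11 | (4S)-4-hydroxy-6-[(4-methoxybenzyl)oxy]-4-methylhex-2-ynal | O=CC#C[C@@](C)(O)CCOCc1ccc(OC)cc1
F6 | step 11 | C3 carbinol (both C3 epimers) corresponding to ynone 19 | OC(C#C[C@@](C)(O)CCOCc1ccc(OC)cc1)/C(CO[Si](c1ccccc1)(c1ccccc1)C(C)(C)C)=C\[C@H]1OC(=O)C(CO[Si](C)(C)C(C)(C)C)=C1
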